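Two questions stood on this flask: the apparent orders in reagent and in free catalyst at the moment 10% of the substrate counts as converted.

the same everywhere: free catalyst 5 mol%
- Friday's: substrate 1 M; reagent 0.70 equiv; run made earlier
- flask: substrate 0.50 M; reagent 0.700 equiv

Friday's run (percent of the substrate charged)

| time / d | product / % | substrate / % |
|---|---|---|
| 0.208 | 11.6 | 45.8 |
| 0.333 | 19.1 | 32.7 |
| 0.417 | 23.0 | 26.2 |
| 0.625 | 30.5 | 14.7 |
| 1.04 | 41.0 | 4.9 |
| 1.67 | 46.3 | 1.1 |
| 2.50 | 46.8 | 0 |

(each reading ± 0.3 percentage points)

1. apparent order in reagent when 10% of the substrate are converted (percent change of the rate of making product for one percent more reagent charged)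
2. apparent order in free catalyst when 10% of the substrate are converted (percent change of the rate of making product for one percent more free catalyst charged)

- what is bound to the catalyst counts as converted
- no earlier run changes the charge of free catalyst; that part of a forecast is a guess
- no earlier run changes the charge of reagent; that part of a forecast is a guess

Friday's run changed neither charge, so I had no reckoning for the order in reagent in this flask. For the catalyst I reckoned one quantity, the bound reach, which is the loading divided by the conversion looked at: the share of that conversion that can sit on the catalyst if each catalyst holds one substrate, 50.0%. Bound material counts as converted and the reach is half of the mark, so I expected more catalyst in this flask to reach the mark sooner, with less of it passed on as product. I therefore put the order in free catalyst between 0.5 and 1.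

The forecast gave 0.4 for reagent and 0.95 for free catalyst, holding that the catalyst order should be “close to 1 for a turnover step”, which stands near the top of my range.

The flask gave 0.64 for reagent, above the forecast, and 0.75 for free catalyst, below it and inside my range.

    substrate + free catalyst ⇌ catalyst intermediate A (K = 3.90 M⁻¹, k = 36.1 M⁻¹ h⁻¹)
    reagent + catalyst intermediate A ⇌ catalyst intermediate B (K = 11.0 M⁻¹, k = 5.13 M⁻¹ h⁻¹)
    catalyst intermediate B → free catalyst + product (k = 0.817 h⁻¹)
    2 substrate → homo dimer (k = 0.0816 M⁻¹ h⁻¹)

At the mark, catalyst intermediate B made up 37.8% of the catalyst in this flask, which through the bound reach is 18.9% of the conversion looked at. Counted up to 12.0 d, the midpoint of substrate binding to free catalyst in this flask came at 0.625 d, earlier than the midpoint of product release at 0.734 d.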